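**Plan**

1. Numbering of the bicyclo[3.3.1]nonane: C1 prenyl bridgehead, C2 C=O, C3 prenyl carbon, C4 C–OH, C5 benzoyl bridgehead, C6 CH2, C7 CH(prenyl), C8 CMe2, C9 bridging C=O.
2. Retrosynthesis cuts, in this order: C5–COPh (bridgehead acylation); C5–C6, undone as a 1,2-shift of C6 back to C9, which contracts ring B to a cyclopentanone (C9, C1, C8, C7, C6); then C5–C9 and C3–C4 together, which removes a two-carbon acetate unit (C4–C5) from ring A; then C3–CH2 (conjugate addition), C1–C2 (aldol), C1–CH2 and C8–CH3 (conjugate additions).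
3. Enabling feature: C1 carries both the C9 and the C2 carbonyl, so the electrophile C9 (held in a five-membered ring by a temporary C9–C6 bond) and the nucleophile C3 (enolate carbon next to C2) are 1,4-related across C1 and span exactly the unit C4–C5; C1, C2, C3, C4, C5 and C9 then form ring A.
4. Forward order: cyclopentenone → fully substituted cyclopentanone → ring A by annulation (fused six-five system) → ring B by oxidative ring expansion (C6 from C9 to C5) → bridgehead benzoylation → enol release.
5. Stereochemistry: C7 from commercial (R)-4-silyloxycyclopentenone (anti conjugate addition); C1 by an aldol anti to the C7 prenyl group across C8; C5 is fixed by the bicycle.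

Key step: step 8

Remark: enolised 1,3-diketones (20, 21, 26) are written as one tautomer, the one of the given target structure.
Remark: aqueous NH4Cl or HCl work-ups are assumed, so magnesium, lithium and copper leave as simple halides.

**Step 1**
Reactants: 1 (4R)-4-[(tert-butyldimethylsilyl)oxy]cyclopent-2-en-1-one; 2 (3-methylbut-2-en-1-yl)magnesium chloride
Product: 5 (4R)-4-(3-methylbut-2-en-1-yl)cyclopent-2-en-1-one, via silyl enol ether 3 (not isolated), via silyloxy ketone 4 (not isolated)
Conditions: 2, CuBr·SMe2 (1.5 equiv), TMSCl, THF, −78 °C; 1 M HCl; then DBU, CH2Cl2, 0 °C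
Reagents that add atoms: none
Why: Copper-mediated, silyl chloride-accelerated conjugate addition of the allylic Grignard reagent should deliver the prenyl group through its unsubstituted terminus anti to the silyloxy group, and the β-silyloxy ketone then loses silanol by E1cB elimination, so the C7 stereocentre arises by 1,2-induction from the commercial (R)-enone.

**Step 2**
Reactants: 5 (4R)-4-(3-methylbut-2-en-1-yl)cyclopent-2-en-1-one
Product: 6 trimethyl{[(3S,4R)-3-methyl-4-(3-methylbut-2-en-1-yl)cyclopent-1-en-1-yl]oxy}silane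
Conditions: MeMgBr, CuBr·SMe2 (5 mol %), TMSCl, THF, −78 °C; Et3N quench
Reagents that add atoms: methylmagnesium bromide C[Mg]Br; chlorotrimethylsilane C[Si](C)(C)Cl
Why: Copper-catalysed conjugate addition trans to the prenyl group with in situ O-silylation should give the enol ether regiospecifically; the new methyl-bearing centre becomes sp2 again in step 3, so its configuration does not matter.

**Step 3**
Reactants: 6 trimethyl{[(3S,4R)-3-methyl-4-(3-methylbut-2-en-1-yl)cyclopent-1-en-1-yl]oxy}silane
Product: 7 (4R)-3-methyl-4-(3-methylbut-2-en-1-yl)cyclopent-2-en-1-one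
Conditions: Pd(OAc)2 (10 mol %), O2 (1 atm), DMSO, 25 °C
Reagents that add atoms: none
Why: Saegusa–Ito oxidation (palladation of the silyl enol ether by divalent palladium, then β-hydride elimination) should re-form the enone towards the methyl-bearing carbon, a net β-methylation of 5 that leaves the γ-stereocentre untouched.

**Step 4**
Reactants: 7 (4R)-3-methyl-4-(3-methylbut-2-en-1-yl)cyclopent-2-en-1-one
Product: 9 (2R,4R)-2-[(dimethylamino)methyl]-3,3-dimethyl-4-(3-methylbut-2-en-1-yl)cyclopentan-1-one, via magnesium enolate 8 (not isolated)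
Conditions: MeMgBr, CuBr·SMe2 (10 mol %), THF, −20 °C; then CH2=NMe2+ I−, −20 °C to rt
Reagents that add atoms: methylmagnesium bromide C[Mg]Br; N,N-dimethylmethyleneiminium iodide (Eschenmoser's salt) C=[N+](C)C.[I-]
Why: Copper-catalysed conjugate addition makes the gem-dimethyl carbon C8 and at once the enolate on the hindered side of the ketone, which deprotonation would not give selectively, and Mannich trapping fixes a one-carbon handle there; the new centre is lost in step 5.

**Step 5**
Reactants: 9 (2R,4R)-2-[(dimethylamino)methyl]-3,3-dimethyl-4-(3-methylbut-2-en-1-yl)cyclopentan-1-one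
Product: 11 (4R)-3,3-dimethyl-2-methylidene-4-(3-methylbut-2-en-1-yl)cyclopentan-1-one, via ammonium iodide 10 (not isolated)
Conditions: MeI, CH2Cl2, rt; then sat. aq. NaHCO3, rt
Reagents that add atoms: none
Why: N-Methylation followed by base-induced β-elimination of trimethylamine (Hofmann-type, E1cB) should give the α-methylene ketone, which cannot isomerise into the ring because C8 is quaternary.

**Step 6**
Reactants: 11 (4R)-3,3-dimethyl-2-methylidene-4-(3-methylbut-2-en-1-yl)cyclopentan-1-one; 12 (2-methylprop-1-en-1-yl)magnesium bromide; 13 prop-2-enal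
Product: 15 (2R,4R)-2-(1-hydroxyprop-2-en-1-yl)-3,3-dimethyl-2,4-bis(3-methylbut-2-en-1-yl)cyclopentan-1-one (both carbinol epimers), via magnesium enolate 14 (not isolated)
Conditions: 12 (2.2 equiv), CuI (1.1 equiv), THF, −40 °C; 11, −78 °C; then 13, −78 °C; aq. NH4Cl
Reagents that add atoms: none
Why: Conjugate addition of the alkenyl cuprate to the exocyclic enone writes the C1 prenyl group and gives the tetrasubstituted C9/C1 enolate, whose 1,2-aldol addition to acrolein should form the quaternary centre C1 with the new C1–C2 bond anti to the C7 prenyl group, because the ring pucker that keeps that group pseudoequatorial turns the syn methyl group of C8 over the syn face.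

**Step 7**
Reactants: 15 (2R,4R)-2-(1-hydroxyprop-2-en-1-yl)-3,3-dimethyl-2,4-bis(3-methylbut-2-en-1-yl)cyclopentan-1-one
Product: 16 (2S,4R)-3,3-dimethyl-2,4-bis(3-methylbut-2-en-1-yl)-2-(prop-2-enoyl)cyclopentan-1-one
Conditions: Dess–Martin periodinane, NaHCO3, CH2Cl2, 0 °C to rt
Reagents that add atoms: none
Why: Buffered Dess–Martin oxidation of the allylic carbinol should give the vinyl ketone without retro-aldol cleavage of the non-enolisable 1,3-diketone; the descriptor at C2 changes only because the priorities change.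

**Step 8**
Reactants: 16 (2S,4R)-3,3-dimethyl-2,4-bis(3-methylbut-2-en-1-yl)-2-(prop-2-enoyl)cyclopentan-1-one; 12 (2-methylprop-1-en-1-yl)magnesium bromide; 17 ethyl acetate
Product: 20 (2R,3aS,7aR)-6,7a-dihydroxy-3,3-dimethyl-2,3a,5-tris(3-methylbut-2-en-1-yl)-1,2,3,3a,7,7a-hexahydro-4H-inden-4-one, via side-chain enolate 18 (not isolated), via aldolate 19 (not isolated)
Conditions: 12 (2.2 equiv), CuI (1.1 equiv), THF, −78 °C; then LiCH2CO2Et (from 17, LDA, THF, −78 °C); −78 to 0 °C; 1 M HCl
Reagents that add atoms: none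
Why: The cuprate adds 1,4 to the vinyl ketone, which writes the C3 prenyl group and parks C2 as a regiodefined enolate, so the ester enolate can only add (aldol) to the C9 ring ketone and forms C5–C9, and on warming the C3 enolate carbon attacks the ester carbonyl C4 (Claisen condensation) and forms C3–C4. The closest known reaction type is the annulation of a cyclic ketone enolate with diketene (acylation then aldol) to a ring-fused hydroxy 1,3-diketone, run here in the order aldol then acylation. Ring A closes in the Claisen event as a 6-(enolendo)-exo-trig acyl substitution, and loss of ethoxide followed by deprotonation of the new 1,3-diketone at C3 makes the sequence irreversible. The new carbinol centre C9 is set by the ring fusion: only the adduct with CH2CO2Et cis to the C2 arm on C1 can close to the cis-fused six-five system, that face is also anti to the C1 and C7 prenyl groups, and the aldol is reversible so the other adduct drains back; C3 is enolic and not stereogenic. The step needs addition at C9 to outrun proton transfer from C6 and retro-aldol cleavage, which low temperature, the lithium counter-ion and the enolate state of C2 (no acceptor for a C9–C1 retro-aldol) should secure.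

**Step 9**
Reactants: 20 (2R,3aS,7aR)-6,7a-dihydroxy-3,3-dimethyl-2,3a,5-tris(3-methylbut-2-en-1-yl)-1,2,3,3a,7,7a-hexahydro-4H-inden-4-one
Product: 21 (1S,5S,7R)-4-hydroxy-8,8-dimethyl-1,3,7-tris(3-methylbut-2-en-1-yl)bicyclo[3.3.1]non-3-ene-2,9-dione
Conditions: PhI(OAc)2, KOH, MeOH, 0 °C; aq. HCl
Reagents that add atoms: none
Why: Oxidative ring expansion by trivalent iodine, in which iodanylation of the diketonate at C3, enolisation towards C5 and a vinylogous semipinacol 1,2-shift of C6 from C9 to C5 with loss of iodobenzene should turn the carbinol C9 into the bridging ketone and the fused six-five skeleton into the bicyclo[3.3.1]nonane, whose new bridgehead C5 can only form in the configuration dictated by C1.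

**Step 10**
Reactants: 21 (1S,5S,7R)-4-hydroxy-8,8-dimethyl-1,3,7-tris(3-methylbut-2-en-1-yl)bicyclo[3.3.1]non-3-ene-2,9-dione
Product: 22 (1S,5S,7R)-4-methoxy-8,8-dimethyl-1,3,7-tris(3-methylbut-2-en-1-yl)bicyclo[3.3.1]non-3-ene-2,9-dione
Conditions: TMSCHN2, MeOH/toluene, 0 °C to rt
Reagents that add atoms: (trimethylsilyl)diazomethane C[Si](C)(C)C=[N+]=[N-]
Why: O-Methylation of the vinylogous acid masks the acidic 1,3-diketone for the carbanion chemistry of step 11 and is expected at the less hindered oxygen next to the bridgehead C–H; the regioisomeric enol ether would undergo steps 11 and 12 in the same way and converge on 26.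

**Step 11**
Reactants: 22 (1S,5S,7R)-4-methoxy-8,8-dimethyl-1,3,7-tris(3-methylbut-2-en-1-yl)bicyclo[3.3.1]non-3-ene-2,9-dione; 23 benzoyl chloride
Product: 25 (1R,5S,7R)-5-benzoyl-4-methoxy-8,8-dimethyl-1,3,7-tris(3-methylbut-2-en-1-yl)bicyclo[3.3.1]non-3-ene-2,9-dione, via bridgehead organolithium 24 (not isolated)
Conditions: LDA, THF, −78 °C; then 23, −78 to 0 °C
Reagents that add atoms: none
Why: Bridgehead lithiation at C5, the only acidic C–H left and flanked by the C9 ketone, should give a configurationally locked carbanion that is C-acylated by benzoyl chloride with necessary retention; the descriptor at C1 changes only by priority.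

**Step 12**
Reactants: 25 (1R,5S,7R)-5-benzoyl-4-methoxy-8,8-dimethyl-1,3,7-tris(3-methylbut-2-en-1-yl)bicyclo[3.3.1]non-3-ene-2,9-dione
Product: 26 (1R,5S,7R)-5-benzoyl-4-hydroxy-8,8-dimethyl-1,3,7-tris(3-methylbut-2-en-1-yl)bicyclo[3.3.1]non-3-ene-2,9-dione
Conditions: LiCl, DMSO, 120 °C; aq. HCl
Reagents that add atoms: none
Why: Chloride attacks the methyl group of the vinylogous ester (Krapcho-type SN2 demethylation) and should release the enolised 1,3-diketone under non-basic, non-hydrolytic conditions that spare the acyl groups on C1 and C5.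

**Compound list**

1 | (4R)-4-[(tert-butyldimethylsilyl)oxy]cyclopent-2-en-1-one | O=C1C=C[C@H](O[Si](C)(C)C(C)(C)C)C1 | starting material
2 | (3-methylbut-2-en-1-yl)magnesium chloride | CC(C)=CC[Mg]Cl | starting material
3 | tert-butyl(dimethyl){[(1R,2R)-2-(3-methylbut-2-en-1-yl)-4-(trimethylsilyloxy)cyclopent-3-en-1-yl]oxy}silane | C[Si](C)(C)OC1=C[C@@H](CC=C(C)C)[C@H](O[Si](C)(C)C(C)(C)C)C1 | intermediate
4 | (3R,4R)-4-[(tert-butyldimethylsilyl)oxy]-3-(3-methylbut-2-en-1-yl)cyclopentan-1-one | O=C1C[C@@H](CC=C(C)C)[C@H](O[Si](C)(C)C(C)(C)C)C1 | intermediate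
5 | (4R)-4-(3-methylbut-2-en-1-yl)cyclopent-2-en-1-one | O=C1C=C[C@H](CC=C(C)C)C1 | intermediate
6 | trimethyl{[(3S,4R)-3-methyl-4-(3-methylbut-2-en-1-yl)cyclopent-1-en-1-yl]oxy}silane | C[Si](C)(C)OC1=C[C@@H](C)[C@H](CC=C(C)C)C1 | intermediate
7 | (4R)-3-methyl-4-(3-methylbut-2-en-1-yl)cyclopent-2-en-1-one | O=C1C=C(C)[C@H](CC=C(C)C)C1 | intermediate
8 | bromomagnesium (4R)-3,3-dimethyl-4-(3-methylbut-2-en-1-yl)cyclopent-1-en-1-olate | Br[Mg]OC1=CC(C)(C)[C@H](CC=C(C)C)C1 | intermediate
9 | (2R,4R)-2-[(dimethylamino)methyl]-3,3-dimethyl-4-(3-methylbut-2-en-1-yl)cyclopentan-1-one | O=C1C[C@@H](CC=C(C)C)C(C)(C)[C@@H]1CN(C)C | intermediate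
10 | [(1R,3R)-2,2-dimethyl-3-(3-methylbut-2-en-1-yl)-5-oxocyclopentyl]-N,N,N-trimethylmethanaminium iodide | O=C1C[C@@H](CC=C(C)C)C(C)(C)[C@@H]1C[N+](C)(C)C.[I-] | intermediate
11 | (4R)-3,3-dimethyl-2-methylidene-4-(3-methylbut-2-en-1-yl)cyclopentan-1-one | O=C1C[C@@H](CC=C(C)C)C(C)(C)C1=C | intermediate
12 | (2-methylprop-1-en-1-yl)magnesium bromide | CC(C)=C[Mg]Br | starting material
13 | prop-2-enal (acrolein) | C=CC=O | starting material
14 | bromomagnesium (4R)-3,3-dimethyl-2,4-bis(3-methylbut-2-en-1-yl)cyclopent-1-en-1-olate | Br[Mg]OC1=C(CC=C(C)C)C(C)(C)[C@H](CC=C(C)C)C1 | intermediate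
15 | (2R,4R)-2-(1-hydroxyprop-2-en-1-yl)-3,3-dimethyl-2,4-bis(3-methylbut-2-en-1-yl)cyclopentan-1-one, both carbinol epimers | O=C1C[C@@H](CC=C(C)C)C(C)(C)[C@]1(CC=C(C)C)C(O)C=C | intermediate
16 | (2S,4R)-3,3-dimethyl-2,4-bis(3-methylbut-2-en-1-yl)-2-(prop-2-enoyl)cyclopentan-1-one | O=C1C[C@@H](CC=C(C)C)C(C)(C)[C@]1(CC=C(C)C)C(=O)C=C | intermediate
17 | ethyl acetate | CC(=O)OCC | starting material
18 | bromomagnesium 1-[(1R,3R)-2,2-dimethyl-1,3-bis(3-methylbut-2-en-1-yl)-5-oxocyclopentyl]-5-methylhexa-1,4-dien-1-olate | O=C1C[C@@H](CC=C(C)C)C(C)(C)[C@]1(CC=C(C)C)C(O[Mg]Br)=CCC=C(C)C | intermediate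
19 | aldolate of 18: C9 lithium alkoxide bearing CH2CO2Et cis to the enolate arm, configuration as in 20 | [Li]O[C@@]1(CC(=O)OCC)C[C@@H](CC=C(C)C)C(C)(C)[C@]1(CC=C(C)C)C(O[Mg]Br)=CCC=C(C)C | intermediate
20 | (2R,3aS,7aR)-6,7a-dihydroxy-3,3-dimethyl-2,3a,5-tris(3-methylbut-2-en-1-yl)-1,2,3,3a,7,7a-hexahydro-4H-inden-4-one | O[C@@]12C[C@@H](CC=C(C)C)C(C)(C)[C@]1(CC=C(C)C)C(=O)C(CC=C(C)C)=C(O)C2 | intermediate
21 | (1S,5S,7R)-4-hydroxy-8,8-dimethyl-1,3,7-tris(3-methylbut-2-en-1-yl)bicyclo[3.3.1]non-3-ene-2,9-dione | CC(C)=CCC1=C(O)[C@@H]2C[C@@H](CC=C(C)C)C(C)(C)[C@](CC=C(C)C)(C1=O)C2=O | intermediate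
22 | (1S,5S,7R)-4-methoxy-8,8-dimethyl-1,3,7-tris(3-methylbut-2-en-1-yl)bicyclo[3.3.1]non-3-ene-2,9-dione | CC(C)=CCC1=C(OC)[C@@H]2C[C@@H](CC=C(C)C)C(C)(C)[C@](CC=C(C)C)(C1=O)C2=O | intermediate
23 | benzoyl chloride | O=C(Cl)c1ccccc1 | starting material
24 | 5-lithio derivative of 22 (bridgehead organolithium) | CC(C)=CCC1=C(OC)[C@]2([Li])C[C@@H](CC=C(C)C)C(C)(C)[C@](CC=C(C)C)(C1=O)C2=O | intermediate
25 | (1R,5S,7R)-5-benzoyl-4-methoxy-8,8-dimethyl-1,3,7-tris(3-methylbut-2-en-1-yl)bicyclo[3.3.1]non-3-ene-2,9-dione | CC(C)=CCC1=C(OC)[C@]2(C(=O)c3ccccc3)C[C@@H](CC=C(C)C)C(C)(C)[C@](CC=C(C)C)(C1=O)C2=O | intermediate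
26 | (1R,5S,7R)-5-benzoyl-4-hydroxy-8,8-dimethyl-1,3,7-tris(3-methylbut-2-en-1-yl)bicyclo[3.3.1]non-3-ene-2,9-dione | CC(C)=CCC1=C(O)[C@]2(C(=O)c3ccccc3)C[C@@H](CC=C(C)C)C(C)(C)[C@](CC=C(C)C)(C1=O)C2=O | target

**Summary**

Total step count: 12. Longest linear sequence: 12 steps (1 to 26).

Steps most likely to fail:

Step 8. Proton transfer from C6 to the ester enolate (enolisation of the cyclopentanone instead of addition), scrambling of the C3 enolate to the ring side, or slow Claisen closure may erode the cascade. Fallback: the three events are separated. Setting out from 16, the cuprate addition is run with TMSCl to give the trimethylsilyl enol ether F1, in which C2 stays masked. The lithium enolate of ethyl acetate (with CeCl3 if enolisation persists) is then added to the C9 ketone, and mild acidic work-up gives the hydroxy keto ester F2. LiHMDS (3 equiv, THF, 0 °C) finally closes ring A by Claisen condensation, and the route is rejoined at 20.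

Step 9. The iodanylated C3 is quaternary here, so substitution at C3 by methoxide or acetate, or attack by a prenyl double bond, may outrun the 1,2-shift; elimination of the tertiary carbinol is a further drain. Fallback: a redox-neutral semipinacol with a built-in leaving group. Setting out from 16, step 8 is run with the lithium enolate of ethyl (phenylselanyl)acetate in place of that of 17, which gives the 7-(phenylselanyl) derivative of 20 F3. AgBF4 (CH2Cl2, 0 °C) then activates the selenide, and the known ring expansion of β-hydroxy selenides moves C6 from C9 to C5. The route is rejoined at 21.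

Step 6. Facial selectivity of the aldol that sets C1 rests on 1,3-induction across C8 and may be poor; 1,4- instead of 1,2-addition to acrolein is a second leak. Fallback: the order at C1 is reversed and the centre is set under reagent control. Setting out from 7, the magnesium enolate 8 is trapped with 5-methylhex-4-enal to give the aldol F4, which Dess–Martin periodinane oxidises to the enolisable 1,3-diketone F5. Allylic alkylation with methyl 3-methylbut-2-en-1-yl carbonate, Pd2(dba)3 (zerovalent palladium) and a chiral bis(2-diphenylphosphinobenzamide) ligand of trans-cyclohexane-1,2-diamine then gives the quaternary diketone F6; the ligand enantiomer is chosen to place the prenyl group syn to the C7 prenyl group. Addition of the lithium enolate of ethyl acetate to C9 followed by LiHMDS closes ring A, and the route is rejoined at 20.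

**Further compounds**

F1 | step 8 | (2R,4R)-3,3-dimethyl-2,4-bis(3-methylbut-2-en-1-yl)-2-[5-methyl-1-(trimethylsilyloxy)hexa-1,4-dien-1-yl]cyclopentan-1-one | O=C1C[C@@H](CC=C(C)C)C(C)(C)[C@]1(CC=C(C)C)C(O[Si](C)(C)C)=CCC=C(C)C
F2 | step 8 | ethyl 2-[(1R,2S,4R)-1-hydroxy-3,3-dimethyl-2,4-bis(3-methylbut-2-en-1-yl)-2-(5-methylhex-4-enoyl)cyclopentyl]acetate | CCOC(=O)C[C@]1(O)C[C@@H](CC=C(C)C)C(C)(C)[C@]1(CC=C(C)C)C(=O)CCC=C(C)C
F3 | step 9 | 7-(phenylselanyl) derivative of 20, either epimer at the selenium-bearing carbon | O[C@@]12C[C@@H](CC=C(C)C)C(C)(C)[C@]1(CC=C(C)C)C(=O)C(CC=C(C)C)=C(O)C2[Se]c1ccccc1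
F4 | step 6 | (4R)-2-(1-hydroxy-5-methylhex-4-en-1-yl)-3,3-dimethyl-4-(3-methylbut-2-en-1-yl)cyclopentan-1-one, mixture at C2 and the carbinol | O=C1C[C@@H](CC=C(C)C)C(C)(C)C1C(O)CCC=C(C)C
F5 | step 6 | (4R)-3,3-dimethyl-4-(3-methylbut-2-en-1-yl)-2-(5-methylhex-4-enoyl)cyclopentan-1-one, C2 epimerisable | O=C1C[C@@H](CC=C(C)C)C(C)(C)C1C(=O)CCC=C(C)C
F6 | step 6 | (2R,4R)-3,3-dimethyl-2,4-bis(3-methylbut-2-en-1-yl)-2-(5-methylhex-4-enoyl)cyclopentan-1-one | O=C1C[C@@H](CC=C(C)C)C(C)(C)[C@]1(CC=C(C)C)C(=O)CCC=C(C)C
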